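**Plan**

1. Cuts: (a) C9–C11, the sp2–sp3 bond between the dienyl decalin and the two-carbon arm of the benzoxepanone half; (b) C3–C4 of ring A in the decalin half; (c) O–C4' of the oxepane and the C5'–O bond behind it. (Terpenoid locants: C1–C10 decalin, C11/C12 linker, primed locants for the benzoxepane half, O between C4' and C5'.)
2. Both halves come from carvone, alkylated twice at the α'-carbon: (R)-carvone is ring B, onto which ring A is closed; (S)-carvone is the cyclohexane ring, onto which the oxepane and then the vinyl arm are built.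
3. Feature used: C4 of ring A is the internal carbon of the isopropenyl group that carvone places on C5 of ring B, and C3 is an aldehyde carbon at the end of the three-carbon arm on the neighbouring quaternary C10. Hydrogen-atom transfer to the =CH2 makes C4 a tertiary radical that closes ring A on C3=O and creates the second C4 methyl in the same event.
4. Stereochemistry: the carvone stereocentre (C5, C5') directs the second alkylation anti (C10, C10'); the trans ring fusion is inherited and C3 comes from a chair closure with equatorial oxygen. C5'–O arises by Criegee rearrangement with retention, C8' by hydrogenation anti to the angular methyl, C9' by hydride delivery to the open face.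
5. End game: dienyl triflate (diene set by γ-enolisation) plus alkylborane (B-alkyl Suzuki), then oxidation at C3' and desilylation at C3.

Key step: step 4

Remark: 5-iodo-2-methylpent-2-ene is taken as a catalogue reagent.
Remark: the C3' configuration fixed in step 9 only serves to give single diastereomers; it is erased when C3' becomes the ketone in step 18.

**Route**

Step 1
Reactants: 1 (R)-(−)-carvone
Product: 3 (5R,6S)-2,6-dimethyl-5-(prop-1-en-2-yl)cyclohex-2-en-1-one, via lithium dienolate 2 (not isolated)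
Conditions: LiN(i-Pr)2, THF, −78 °C; MeI, −78 → 0 °C
Reagents that add atoms: iodomethane, CI
Why: Kinetic α'-deprotonation and C-methylation of the cross-conjugated dienolate (ketone enolate alkylation) should give mainly the trans isomer, and the configuration of this carbon is of no consequence because it is planarised again in step 2.

Step 2
Reactants: 3 (5R,6S)-2,6-dimethyl-5-(prop-1-en-2-yl)cyclohex-2-en-1-one
Product: 5 (5S,6S)-2,6-dimethyl-5-(prop-1-en-2-yl)-6-(prop-2-en-1-yl)cyclohex-2-en-1-one, via lithium dienolate 4 (not isolated)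
Conditions: LiN(i-Pr)2, THF, −78 °C; allyl bromide, DMPU, −78 → 0 °C
Reagents that add atoms: allyl bromide, C=CCBr
Why: A second enolate alkylation should bring the allyl group in anti to the neighbouring isopropenyl group, which sets the quaternary centre (the later C10) with its methyl cis to the isopropenyl group.

Step 3
Reactants: 5 (5S,6S)-2,6-dimethyl-5-(prop-1-en-2-yl)-6-(prop-2-en-1-yl)cyclohex-2-en-1-one
Product: 6 3-[(1S,6S)-1,3-dimethyl-2-oxo-6-(prop-1-en-2-yl)cyclohex-3-en-1-yl]propanal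
Conditions: PdCl2(PhCN)2 (12 mol %), CuCl2·2H2O (12 mol %), AgNO2 (6 mol %), O2 (1 atm), t-BuOH/MeNO2, rt
Reagents that add atoms: dioxygen, O=O
Why: The nitrite-modified, aldehyde-selective (anti-Markovnikov) Wacker oxidation should oxidise only the monosubstituted allyl alkene at its terminal carbon, the isopropenyl group and the enone being inert, and it touches no stereocentre.

Step 4
Reactants: 6 3-[(1S,6S)-1,3-dimethyl-2-oxo-6-(prop-1-en-2-yl)cyclohex-3-en-1-yl]propanal
Product: 7 (4aS,6S,8aS)-6-hydroxy-2,5,5,8a-tetramethyl-4a,5,6,7,8,8a-hexahydronaphthalen-1(4H)-one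
Conditions: Fe(acac)3 (0.3 equiv), PhSiH3 (2.5 equiv), EtOH, 60 °C, 0.02 M
Reagents that add atoms: none
Why: An iron hydride formed from Fe(acac)3 and PhSiH3 transfers a hydrogen atom to the CH2 terminus of the electron-rich isopropenyl group, the tertiary C4 radical adds to the aldehyde carbon C3, and the alkoxy radical is reduced by the low-valent iron/ethanol couple, which makes the reversible addition productive. The closest known reaction type is the iron-hydride (MHAT) reductive coupling of unactivated alkenes with carbonyl groups, here joining the Markovnikov alkene carbon and the carbonyl carbon, two centres that are both electrophilic in polar chemistry. Ring A closes in the 6-exo-trig mode through a chair transition state on the trans-diequatorial C5 and C10 substituents of ring B, so the trans ring fusion is inherited from 6 and C4, which receives its second methyl, is not a stereocentre. C3 is the only new stereocentre and is controlled by the chair transition state with the carbonyl oxygen pseudo-equatorial, helped by reopening of the more strained axial alkoxy radical, which should give the equatorial 3β (3S) alcohol. The step needs hydrogen-atom transfer to the 1,1-disubstituted alkene and not to the enone, and cyclisation faster than quenching of the radical. The first is secured by the preference of metal-hydride HAT for electron-rich alkenes, the second by the fast 6-exo attack on an aldehyde held in reach by the quaternary C10 and by high dilution.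

Step 5
Reactants: 7 (4aS,6S,8aS)-6-hydroxy-2,5,5,8a-tetramethyl-4a,5,6,7,8,8a-hexahydronaphthalen-1(4H)-one
Product: 8 (4aS,6S,8aS)-2,5,5,8a-tetramethyl-6-[(triethylsilyl)oxy]-4a,5,6,7,8,8a-hexahydronaphthalen-1(4H)-one
Conditions: Et3SiOTf, 2,6-lutidine, CH2Cl2, −78 → 0 °C
Reagents that add atoms: triethylsilyl trifluoromethanesulfonate, CC[Si](CC)(CC)OS(=O)(=O)C(F)(F)F
Why: Silyl ether protection of the hindered secondary alcohol with the silyl triflate masks the C3 hydroxyl for the enolisation, the borane and the oxidation that follow, and no stereocentre is affected.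

Step 6
Reactants: 8 (4aS,6S,8aS)-2,5,5,8a-tetramethyl-6-[(triethylsilyl)oxy]-4a,5,6,7,8,8a-hexahydronaphthalen-1(4H)-one
Product: 10 (4aS,6S,8aS)-2,5,5,8a-tetramethyl-6-[(triethylsilyl)oxy]-4a,5,6,7,8,8a-hexahydronaphthalen-1-yl trifluoromethanesulfonate, via potassium dienolate 9 (not isolated)
Conditions: KN(SiMe3)2, THF, −78 → −20 °C; PhNTf2, −78 °C → rt
Reagents that add atoms: N-phenylbis(trifluoromethanesulfonimide), FC(F)(F)S(=O)(=O)N(c1ccccc1)S(=O)(=O)C(F)(F)F
Why: Because C10 is quaternary the base can only remove a γ-hydrogen at C6, and O-sulfonylation of the linear dienolate (enol triflate formation) should give the 2-triflyloxy-1,3-diene with the C6=C7 and C8=C9 double bonds already in their final positions.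

Step 7
Reactants: 11 (S)-(+)-carvone
Product: 13 (5S,6R)-2,6-dimethyl-5-(prop-1-en-2-yl)cyclohex-2-en-1-one, via lithium dienolate 12 (not isolated)
Conditions: LiN(i-Pr)2, THF, −78 °C; MeI, −78 → 0 °C
Reagents that add atoms: iodomethane, CI
Why: The same enolate methylation as in step 1, run in the enantiomeric series, and again the configuration of the methylated carbon is erased in the next step.

Step 8
Reactants: 13 (5S,6R)-2,6-dimethyl-5-(prop-1-en-2-yl)cyclohex-2-en-1-one
Product: 15 (5R,6R)-2,6-dimethyl-6-(4-methylpent-3-en-1-yl)-5-(prop-1-en-2-yl)cyclohex-2-en-1-one, via lithium dienolate 14 (not isolated)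
Conditions: LiN(i-Pr)2, THF, −78 °C; 5-iodo-2-methylpent-2-ene, DMPU, −78 °C → rt
Reagents that add atoms: 5-iodo-2-methylpent-2-ene, CC(C)=CCCI
Why: Enolate alkylation with the primary homoprenyl iodide, again anti to the isopropenyl group, should set the quaternary C10' with its methyl cis to the isopropenyl group (the later C5'–O bond) and the chain that becomes C1'–C4' trans to it.

Step 9
Reactants: 15 (5R,6R)-2,6-dimethyl-6-(4-methylpent-3-en-1-yl)-5-(prop-1-en-2-yl)cyclohex-2-en-1-one
Product: 16 (5R,6R)-6-{2-[(2R)-3,3-dimethyloxiran-2-yl]ethyl}-2,6-dimethyl-5-(prop-1-en-2-yl)cyclohex-2-en-1-one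
Conditions: Shi ketone (D-fructose-derived, 30 mol %), KHSO5 (Oxone), K2CO3, Bu4NHSO4, MeCN/CH2(OMe)2/aq. Na2B4O7, 0 °C
Reagents that add atoms: potassium peroxymonosulfate, [K+].[O-]S(=O)(=O)OO
Why: Shi epoxidation (chiral dioxirane) should select the electron-rich trisubstituted alkene over the 1,1-disubstituted and the enone alkenes and give the (R)-epoxide under catalyst control, and the epoxide also masks this alkene against ozone in step 10.

Step 10
Reactants: 16 (5R,6R)-6-{2-[(2R)-3,3-dimethyloxiran-2-yl]ethyl}-2,6-dimethyl-5-(prop-1-en-2-yl)cyclohex-2-en-1-one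
Product: 19 (1S,2R)-2-{2-[(2R)-3,3-dimethyloxiran-2-yl]ethyl}-2,4-dimethyl-3-oxocyclohex-4-en-1-yl acetate, via methoxy hydroperoxide 17 (not isolated), via peroxyacetate 18 (not isolated)
Conditions: O3, CH2Cl2/MeOH, −78 °C; then Ac2O, Et3N, DMAP (cat.), CH2Cl2, 0 °C → rt
Reagents that add atoms: ozone, [O-][O+]=O; methanol, CO
Why: Ozonolysis in methanol followed by acylation of the α-methoxy hydroperoxide triggers the Criegee rearrangement, in which C5' migrates from carbon to oxygen with retention, so the isopropenyl group is replaced by an acetoxy group of the same configuration (the acetyl carbons are the former isopropenyl carbons), while the electron-poor enone alkene does not compete.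

Step 11
Reactants: 19 (1S,2R)-2-{2-[(2R)-3,3-dimethyloxiran-2-yl]ethyl}-2,4-dimethyl-3-oxocyclohex-4-en-1-yl acetate
Product: 21 (5S,6R)-5-hydroxy-6-[(3R)-3-hydroxy-4-methylpent-4-en-1-yl]-2,6-dimethylcyclohex-2-en-1-one, via allyl silyl ether 20 (not isolated)
Conditions: Me3SiOTf, DBU, toluene, 0 °C → rt; then K2CO3, MeOH, 0 °C → rt
Reagents that add atoms: none
Why: Silyl triflate-induced opening of the epoxide at its tertiary carbon with loss of a methyl proton (Noyori isomerisation of an epoxide to an allyl silyl ether) leaves the oxygen on C3' and a 1,1-disubstituted alkene at C4', and mild methanolysis then removes the silyl ether and the acetate without touching C3', C5' or C10'.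

Step 12
Reactants: 21 (5S,6R)-5-hydroxy-6-[(3R)-3-hydroxy-4-methylpent-4-en-1-yl]-2,6-dimethylcyclohex-2-en-1-one
Product: 23 (3R,5aR,9aS)-3-hydroxy-2,2,5a,7-tetramethyl-2,3,4,5,5a,9a-hexahydro-1-benzoxepin-6(9H)-one, via organomercury trifluoroacetate 22 (not isolated)
Conditions: Hg(O2CCF3)2, CH2Cl2, 0 °C → rt; then Bu3SnH, THF, 0 °C
Reagents that add atoms: none
Why: In this intramolecular alkoxymercuration the C5' hydroxyl attacks the mercurinium ion at the tertiary carbon C4', which is at once the Markovnikov and the 7-exo-trig mode (the alternative would need an eight-membered ring), tin hydride demercuration turns the CH2Hg group into the second C4' methyl, and the trans ring fusion follows from the trans C5'–O/C10'–C1' arrangement already present.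

Step 13
Reactants: 23 (3R,5aR,9aS)-3-hydroxy-2,2,5a,7-tetramethyl-2,3,4,5,5a,9a-hexahydro-1-benzoxepin-6(9H)-one
Product: 24 (3R,5aR,7R,9aS)-3-hydroxy-2,2,5a,7-tetramethyloctahydro-1-benzoxepin-6(2H)-one
Conditions: H2 (1 atm), Pd/C, EtOAc, rt
Reagents that add atoms: none
Why: Heterogeneous hydrogenation of the enone C=C should occur from the face opposite the axial angular methyl on C10', giving the C8' methyl cis to it as the kinetic product under neutral conditions.

Step 14
Reactants: 24 (3R,5aR,7R,9aS)-3-hydroxy-2,2,5a,7-tetramethyloctahydro-1-benzoxepin-6(2H)-one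
Product: 25 (3R,5aR,6R,7R,9aS)-2,2,5a,7-tetramethyloctahydro-2H-spiro[1-benzoxepine-6,2'-oxiran]-3-ol
Conditions: Me3SI, n-BuLi, THF, 0 °C; then 24, 0 °C → rt
Reagents that add atoms: trimethylsulfonium iodide, C[S+](C)C.[I-]
Why: Corey–Chaykovsky methylene transfer from the weakly basic sulfonium ylide should add to the hindered ketone from the face not blocked by the two axial methyl groups without epimerising C8'.

Step 15
Reactants: 25 (3R,5aR,6R,7R,9aS)-2,2,5a,7-tetramethyloctahydro-2H-spiro[1-benzoxepine-6,2'-oxiran]-3-ol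
Product: 26 (3R,5aS,6R,7R,9aS)-3-hydroxy-2,2,5a,7-tetramethyldecahydro-1-benzoxepine-6-carbaldehyde
Conditions: BF3·OEt2, CH2Cl2, −78 °C
Reagents that add atoms: none
Why: The Lewis acid-promoted Meinwald rearrangement (ionisation at the tertiary C9' and 1,2-hydride shift) should deliver the hydrogen to the open face and give the aldehyde with the formyl group equatorial, which is also the thermodynamically preferred C9' epimer.

Step 16
Reactants: 26 (3R,5aS,6R,7R,9aS)-3-hydroxy-2,2,5a,7-tetramethyldecahydro-1-benzoxepine-6-carbaldehyde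
Product: 27 (3R,5aS,6R,7R,9aS)-6-ethenyl-2,2,5a,7-tetramethyldecahydro-1-benzoxepin-3-ol
Conditions: Ph3PCH3Br, KOt-Bu, THF, 0 °C → rt
Reagents that add atoms: methyltriphenylphosphonium bromide, C[P+](c1ccccc1)(c1ccccc1)c1ccccc1.[Br-]
Why: Wittig methylenation of the aldehyde gives the vinyl group (C12=C11) without affecting the stereocentres.

Step 17
Reactants: 27 (3R,5aS,6R,7R,9aS)-6-ethenyl-2,2,5a,7-tetramethyldecahydro-1-benzoxepin-3-ol; 10 (4aS,6S,8aS)-2,5,5,8a-tetramethyl-6-[(triethylsilyl)oxy]-4a,5,6,7,8,8a-hexahydronaphthalen-1-yl trifluoromethanesulfonate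
Product: 29 (3R,5aS,6R,7R,9aS)-2,2,5a,7-tetramethyl-6-(2-{(4aR,6S,8aS)-2,5,5,8a-tetramethyl-6-[(triethylsilyl)oxy]-4a,5,6,7,8,8a-hexahydronaphthalen-1-yl}ethyl)decahydro-1-benzoxepin-3-ol, via B-alkyl-9-BBN borane 28 (not isolated)
Conditions: 9-BBN-H (2.4 equiv), THF, rt; then 10, Pd(dppf)Cl2 (10 mol %), AsPh3, Cs2CO3, DMF/H2O, rt → 50 °C
Reagents that add atoms: none
Why: Anti-Markovnikov hydroboration of the vinyl group and B-alkyl Suzuki–Miyaura coupling of the primary alkylborane with the dienyl triflate join C11 to C9, the C3' hydroxyl is carried as its borinate and freed in the aqueous medium, and no stereocentre is involved.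

Step 18
Reactants: 29 (3R,5aS,6R,7R,9aS)-2,2,5a,7-tetramethyl-6-(2-{(4aR,6S,8aS)-2,5,5,8a-tetramethyl-6-[(triethylsilyl)oxy]-4a,5,6,7,8,8a-hexahydronaphthalen-1-yl}ethyl)decahydro-1-benzoxepin-3-ol
Product: 30 (5aS,6R,7R,9aS)-2,2,5a,7-tetramethyl-6-(2-{(4aR,6S,8aS)-2,5,5,8a-tetramethyl-6-[(triethylsilyl)oxy]-4a,5,6,7,8,8a-hexahydronaphthalen-1-yl}ethyl)octahydro-1-benzoxepin-3(2H)-one
Conditions: Dess–Martin periodinane, NaHCO3, CH2Cl2, 0 °C → rt
Reagents that add atoms: none
Why: Dess–Martin oxidation converts the only free hydroxyl (C3') into the oxepanone carbonyl, the C3 hydroxyl being silylated, and removes the auxiliary C3' stereocentre.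

Step 19
Reactants: 30 (5aS,6R,7R,9aS)-2,2,5a,7-tetramethyl-6-(2-{(4aR,6S,8aS)-2,5,5,8a-tetramethyl-6-[(triethylsilyl)oxy]-4a,5,6,7,8,8a-hexahydronaphthalen-1-yl}ethyl)octahydro-1-benzoxepin-3(2H)-one
Product: 31 (5aS,6R,7R,9aS)-6-{2-[(4aR,6S,8aS)-6-hydroxy-2,5,5,8a-tetramethyl-4a,5,6,7,8,8a-hexahydronaphthalen-1-yl]ethyl}-2,2,5a,7-tetramethyloctahydro-1-benzoxepin-3(2H)-one
Conditions: HF·pyridine, pyridine, THF, 0 °C → rt
Reagents that add atoms: none
Why: Fluoride-mediated cleavage of the triethylsilyl ether (desilylation) under buffered conditions frees the C3 hydroxyl without touching the diene or the α-alkoxy ketone.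

**Compound list**

1 | (R)-(−)-carvone, (5R)-2-methyl-5-(prop-1-en-2-yl)cyclohex-2-en-1-one | O=C1C(C)=CC[C@@H](C(C)=C)C1 | starting material
2 | lithium (3R)-6-methyl-3-(prop-1-en-2-yl)cyclohexa-1,5-dien-1-olate | CC1=CC[C@@H](C(C)=C)C=C1O[Li] | intermediate (not isolated)
3 | (5R,6S)-2,6-dimethyl-5-(prop-1-en-2-yl)cyclohex-2-en-1-one | O=C1C(C)=CC[C@@H](C(C)=C)[C@@H]1C | intermediate
4 | lithium (3S)-2,6-dimethyl-3-(prop-1-en-2-yl)cyclohexa-1,5-dien-1-olate | CC1=CC[C@@H](C(C)=C)C(C)=C1O[Li] | intermediate (not isolated)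
5 | (5S,6S)-2,6-dimethyl-5-(prop-1-en-2-yl)-6-(prop-2-en-1-yl)cyclohex-2-en-1-one | O=C1C(C)=CC[C@@H](C(C)=C)[C@]1(C)CC=C | intermediate
6 | 3-[(1S,6S)-1,3-dimethyl-2-oxo-6-(prop-1-en-2-yl)cyclohex-3-en-1-yl]propanal | O=C1C(C)=CC[C@@H](C(C)=C)[C@]1(C)CCC=O | intermediate
7 | (4aS,6S,8aS)-6-hydroxy-2,5,5,8a-tetramethyl-4a,5,6,7,8,8a-hexahydronaphthalen-1(4H)-one | O=C1C(C)=CC[C@H]2C(C)(C)[C@@H](O)CC[C@]12C | intermediate
8 | (4aS,6S,8aS)-2,5,5,8a-tetramethyl-6-[(triethylsilyl)oxy]-4a,5,6,7,8,8a-hexahydronaphthalen-1(4H)-one | O=C1C(C)=CC[C@H]2C(C)(C)[C@@H](O[Si](CC)(CC)CC)CC[C@]12C | intermediate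
9 | potassium (4aS,6S,8aS)-2,5,5,8a-tetramethyl-6-[(triethylsilyl)oxy]-4a,5,6,7,8,8a-hexahydronaphthalen-1-olate | CC1=C(O[K])[C@@]2(C)CC[C@H](O[Si](CC)(CC)CC)C(C)(C)[C@@H]2C=C1 | intermediate (not isolated)
10 | (4aS,6S,8aS)-2,5,5,8a-tetramethyl-6-[(triethylsilyl)oxy]-4a,5,6,7,8,8a-hexahydronaphthalen-1-yl trifluoromethanesulfonate | CC1=C(OS(=O)(=O)C(F)(F)F)[C@@]2(C)CC[C@H](O[Si](CC)(CC)CC)C(C)(C)[C@@H]2C=C1 | intermediate
11 | (S)-(+)-carvone, (5S)-2-methyl-5-(prop-1-en-2-yl)cyclohex-2-en-1-one | O=C1C(C)=CC[C@H](C(C)=C)C1 | starting material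
12 | lithium (3S)-6-methyl-3-(prop-1-en-2-yl)cyclohexa-1,5-dien-1-olate | CC1=CC[C@H](C(C)=C)C=C1O[Li] | intermediate (not isolated)
13 | (5S,6R)-2,6-dimethyl-5-(prop-1-en-2-yl)cyclohex-2-en-1-one | O=C1C(C)=CC[C@H](C(C)=C)[C@H]1C | intermediate
14 | lithium (3R)-2,6-dimethyl-3-(prop-1-en-2-yl)cyclohexa-1,5-dien-1-olate | CC1=CC[C@H](C(C)=C)C(C)=C1O[Li] | intermediate (not isolated)
15 | (5R,6R)-2,6-dimethyl-6-(4-methylpent-3-en-1-yl)-5-(prop-1-en-2-yl)cyclohex-2-en-1-one | O=C1C(C)=CC[C@H](C(C)=C)[C@@]1(C)CCC=C(C)C | intermediate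
16 | (5R,6R)-6-{2-[(2R)-3,3-dimethyloxiran-2-yl]ethyl}-2,6-dimethyl-5-(prop-1-en-2-yl)cyclohex-2-en-1-one | O=C1C(C)=CC[C@H](C(C)=C)[C@@]1(C)CC[C@H]1OC1(C)C | intermediate
17 | (5S,6R)-6-{2-[(2R)-3,3-dimethyloxiran-2-yl]ethyl}-5-(1-hydroperoxy-1-methoxyethyl)-2,6-dimethylcyclohex-2-en-1-one (both epimers at the peroxyketal carbon) | O=C1C(C)=CC[C@H](C(C)(OC)OO)[C@@]1(C)CC[C@H]1OC1(C)C | intermediate (not isolated)
18 | 1-[(1S,2R)-2-{2-[(2R)-3,3-dimethyloxiran-2-yl]ethyl}-2,4-dimethyl-3-oxocyclohex-4-en-1-yl]-1-methoxyethyl ethaneperoxoate (both epimers at the peroxyketal carbon) | O=C1C(C)=CC[C@H](C(C)(OC)OOC(C)=O)[C@@]1(C)CC[C@H]1OC1(C)C | intermediate (not isolated)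
19 | (1S,2R)-2-{2-[(2R)-3,3-dimethyloxiran-2-yl]ethyl}-2,4-dimethyl-3-oxocyclohex-4-en-1-yl acetate | O=C1C(C)=CC[C@H](OC(C)=O)[C@@]1(C)CC[C@H]1OC1(C)C | intermediate
20 | (1S,2R)-2,4-dimethyl-2-{(3R)-4-methyl-3-[(trimethylsilyl)oxy]pent-4-en-1-yl}-3-oxocyclohex-4-en-1-yl acetate | O=C1C(C)=CC[C@H](OC(C)=O)[C@@]1(C)CC[C@@H](O[Si](C)(C)C)C(C)=C | intermediate (not isolated)
21 | (5S,6R)-5-hydroxy-6-[(3R)-3-hydroxy-4-methylpent-4-en-1-yl]-2,6-dimethylcyclohex-2-en-1-one | O=C1C(C)=CC[C@H](O)[C@@]1(C)CC[C@@H](O)C(C)=C | intermediate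
22 | {[(3R,5aR,9aS)-3-hydroxy-2,5a,7-trimethyl-6-oxo-2,3,4,5,5a,6,9,9a-octahydro-1-benzoxepin-2-yl]methyl}mercury trifluoroacetate (both C2 epimers) | O=C1C(C)=CC[C@@H]2OC(C)(C[Hg]OC(=O)C(F)(F)F)[C@H](O)CC[C@@]12C | intermediate (not isolated)
23 | (3R,5aR,9aS)-3-hydroxy-2,2,5a,7-tetramethyl-2,3,4,5,5a,9a-hexahydro-1-benzoxepin-6(9H)-one | O=C1C(C)=CC[C@@H]2OC(C)(C)[C@H](O)CC[C@@]12C | intermediate
24 | (3R,5aR,7R,9aS)-3-hydroxy-2,2,5a,7-tetramethyloctahydro-1-benzoxepin-6(2H)-one | O=C1[C@H](C)CC[C@@H]2OC(C)(C)[C@H](O)CC[C@@]12C | intermediate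
25 | (3R,5aR,6R,7R,9aS)-2,2,5a,7-tetramethyloctahydro-2H-spiro[1-benzoxepine-6,2'-oxiran]-3-ol | C1O[C@@]12[C@H](C)CC[C@@H]3OC(C)(C)[C@H](O)CC[C@@]23C | intermediate
26 | (3R,5aS,6R,7R,9aS)-3-hydroxy-2,2,5a,7-tetramethyldecahydro-1-benzoxepine-6-carbaldehyde | O=C[C@@H]1[C@H](C)CC[C@@H]2OC(C)(C)[C@H](O)CC[C@@]12C | intermediate
27 | (3R,5aS,6R,7R,9aS)-6-ethenyl-2,2,5a,7-tetramethyldecahydro-1-benzoxepin-3-ol | C=C[C@@H]1[C@H](C)CC[C@@H]2OC(C)(C)[C@H](O)CC[C@@]12C | intermediate
28 | B-alkyl-9-BBN adduct of 27 (boron on the terminal carbon C11, C3' hydroxyl as its 9-BBN borinate) | C(C[C@@H]1[C@H](C)CC[C@@H]2OC(C)(C)[C@H](OB3C4CCCC3CCC4)CC[C@@]12C)B1C2CCCC1CCC2 | intermediate (not isolated)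
29 | (3R,5aS,6R,7R,9aS)-2,2,5a,7-tetramethyl-6-(2-{(4aR,6S,8aS)-2,5,5,8a-tetramethyl-6-[(triethylsilyl)oxy]-4a,5,6,7,8,8a-hexahydronaphthalen-1-yl}ethyl)decahydro-1-benzoxepin-3-ol | CC1=C(CC[C@@H]2[C@H](C)CC[C@@H]3OC(C)(C)[C@H](O)CC[C@]32C)[C@@]2(C)CC[C@H](O[Si](CC)(CC)CC)C(C)(C)[C@@H]2C=C1 | intermediate
30 | (5aS,6R,7R,9aS)-2,2,5a,7-tetramethyl-6-(2-{(4aR,6S,8aS)-2,5,5,8a-tetramethyl-6-[(triethylsilyl)oxy]-4a,5,6,7,8,8a-hexahydronaphthalen-1-yl}ethyl)octahydro-1-benzoxepin-3(2H)-one | CC1=C(CC[C@@H]2[C@H](C)CC[C@@H]3OC(C)(C)C(=O)CC[C@]32C)[C@@]2(C)CC[C@H](O[Si](CC)(CC)CC)C(C)(C)[C@@H]2C=C1 | intermediate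
31 | (5aS,6R,7R,9aS)-6-{2-[(4aR,6S,8aS)-6-hydroxy-2,5,5,8a-tetramethyl-4a,5,6,7,8,8a-hexahydronaphthalen-1-yl]ethyl}-2,2,5a,7-tetramethyloctahydro-1-benzoxepin-3(2H)-one | CC1=C(CC[C@@H]2[C@H](C)CC[C@@H]3OC(C)(C)C(=O)CC[C@]32C)[C@@]2(C)CC[C@H](O)C(C)(C)[C@@H]2C=C1 | target

**Summary**

Total step count: 19. Longest linear sequence: 13 steps (from 11 through steps 7–19).

**Steps most likely to fail**

Step 4 (closure of ring A). The tertiary radical may be quenched by a second hydrogen atom before it cyclises, or the cyclised alkoxy radical may reopen faster than it is reduced. Either process would mean simple hydrogenation of the isopropenyl group, low conversion and poor facial selectivity at C3. The fallback sets out from 6 and comes back at 7, and makes the radical from a halide instead of by hydrogen-atom transfer. Markovnikov addition of HBr (HBr in AcOH, 0 °C, as in the classical preparation of carvone hydrobromide) to the isopropenyl group of 6 should give the tertiary bromide 3-[(1S,6R)-6-(2-bromopropan-2-yl)-1,3-dimethyl-2-oxocyclohex-3-en-1-yl]propanal F1. Slow addition of Bu3SnH with AIBN (benzene, 80 °C) then generates the same C4 radical under conditions in which the stannane traps the cyclised alkoxy radical at once (tin hydride radical cyclisation onto an aldehyde), which should return 7.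

Step 12 (closure of the oxepane). Closure of the seven-membered ring on the mercurinium ion may be slow, so that capture by trifluoroacetate or reversal wins and the tertiary ether does not form. The fallback sets out from 21 and comes back at 23, and builds the quaternary ether carbon by adding a methyl nucleophile to a cyclic oxocarbenium ion instead of by activating the alkene. Ozonolysis of the 1,1-disubstituted alkene of 21 (O3, CH2Cl2/MeOH, −78 °C; Me2S) should give the α-hydroxy methyl ketone (5S,6R)-5-hydroxy-6-[(3R)-3-hydroxy-4-oxopentyl]-2,6-dimethylcyclohex-2-en-1-one F2. Ketalisation with CH(OMe)3 and CSA should close the seven-membered mixed methyl ketal (3R,5aR,9aS)-3-hydroxy-2-methoxy-2,5a,7-trimethyl-2,3,4,5,5a,9a-hexahydro-1-benzoxepin-6(9H)-one F3 (either C2 epimer). AlMe3 (CH2Cl2, −78 → 0 °C) then ionises the ketal and transfers a methyl group to the oxocarbenium ion, which should give 23.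

Step 17 (fragment union). Transmetalation and reductive elimination at the C9–palladium centre, flanked by the quaternary C10 and the methyl-bearing C8, may be slow, so that hydrolysis of the triflate or protodeboronation of the borane overtakes the coupling. The fallback sets out from 27 and comes back at 30: a more nucleophilic alkylzinc reagent is prepared stepwise and the C3' ketone is installed before the union. Hydroboration–oxidation of 27 (9-BBN-H; NaOH, H2O2) should give the diol (3R,5aS,6R,7R,9aS)-6-(2-hydroxyethyl)-2,2,5a,7-tetramethyldecahydro-1-benzoxepin-3-ol F4. I2, PPh3 and imidazole convert the primary hydroxyl into the iodide (3R,5aS,6R,7R,9aS)-6-(2-iodoethyl)-2,2,5a,7-tetramethyldecahydro-1-benzoxepin-3-ol F5. Dess–Martin oxidation gives the iodo ketone (5aS,6R,7R,9aS)-6-(2-iodoethyl)-2,2,5a,7-tetramethyloctahydro-1-benzoxepin-3(2H)-one F6. Zinc insertion (Zn dust, LiCl, THF) gives the alkylzinc iodide {2-[(5aS,6R,7R,9aS)-2,2,5a,7-tetramethyl-3-oxodecahydro-1-benzoxepin-6-yl]ethyl}zinc iodide F7, and Negishi coupling with 10 (Pd(OAc)2, SPhos, THF) should give 30 directly.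

**Further compounds**

F1 | step 4 | 3-[(1S,6R)-6-(2-bromopropan-2-yl)-1,3-dimethyl-2-oxocyclohex-3-en-1-yl]propanal | O=C1C(C)=CC[C@@H](C(C)(C)Br)[C@]1(C)CCC=O
F2 | step 12 | (5S,6R)-5-hydroxy-6-[(3R)-3-hydroxy-4-oxopentyl]-2,6-dimethylcyclohex-2-en-1-one | O=C1C(C)=CC[C@H](O)[C@@]1(C)CC[C@@H](O)C(C)=O
F3 | step 12 | (3R,5aR,9aS)-3-hydroxy-2-methoxy-2,5a,7-trimethyl-2,3,4,5,5a,9a-hexahydro-1-benzoxepin-6(9H)-one (either C2 epimer) | O=C1C(C)=CC[C@@H]2OC(C)(OC)[C@H](O)CC[C@@]12C
F4 | step 17 | (3R,5aS,6R,7R,9aS)-6-(2-hydroxyethyl)-2,2,5a,7-tetramethyldecahydro-1-benzoxepin-3-ol | OCC[C@@H]1[C@H](C)CC[C@@H]2OC(C)(C)[C@H](O)CC[C@@]12C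
F5 | step 17 | (3R,5aS,6R,7R,9aS)-6-(2-iodoethyl)-2,2,5a,7-tetramethyldecahydro-1-benzoxepin-3-ol | ICC[C@@H]1[C@H](C)CC[C@@H]2OC(C)(C)[C@H](O)CC[C@@]12C
F6 | step 17 | (5aS,6R,7R,9aS)-6-(2-iodoethyl)-2,2,5a,7-tetramethyloctahydro-1-benzoxepin-3(2H)-one | ICC[C@@H]1[C@H](C)CC[C@@H]2OC(C)(C)C(=O)CC[C@@]12C
F7 | step 17 | {2-[(5aS,6R,7R,9aS)-2,2,5a,7-tetramethyl-3-oxodecahydro-1-benzoxepin-6-yl]ethyl}zinc iodide | I[Zn]CC[C@@H]1[C@H](C)CC[C@@H]2OC(C)(C)C(=O)CC[C@@]12C
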